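All runs come from a simulation for an exercise; the scatter is artificial.

If you hand these flasks to an integrator before you have reckoned anything, you get numbers with no view of what sets them, so start from what the earlier runs can tell you.

| flask | starting material | partner | second substrate | temperature | remark | time |
|---|---|---|---|---|---|---|
| maple | 0.10 M | 1.2 equiv | 1 equiv | −15 °C | run made earlier |  |
| alder | 0.10 M | 0.60 equiv | 1 equiv | 0 °C | run made earlier |  |
| cedar | 0.10 M | 0.90 equiv | 1 equiv | −15 °C | run made earlier |  |
| Thursday's | 0.10 M (fed, over 15 h) | 1.20 equiv | 1.00 equiv | 0 °C | all else is in the flask from the start; the feed brings no volume worth counting | 10 d |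
| Tuesday's | 0.10 M (fed, over 6.0 d) | 1.20 equiv | 1.00 equiv | 0 °C | all else is in the flask from the start; the feed brings no volume worth counting | 10 d |
| Wednesday's | 0.10 M | 1.20 equiv | 1.00 equiv | 0 °C | everything together at the start | 10 d |
| Saturday's | 0.10 M (in portions, 4, over 6.0 d) | 1.20 equiv | 1.00 equiv | 0 °C | first portion at the start, last at 6.0 d | 10 d |
| Monday's | 0.10 M | 1.20 equiv | 1.00 equiv (fed, over 6.0 d) |  | the addition at −20 °C, then warmed to 0 °C; the feed brings no volume worth counting | 10 d |
| Friday's | 0.10 M | 1.20 equiv | 1.00 equiv |  | everything together at the start at −20 °C, warmed to 0 °C at 6.0 d | 10 d |

- maple (time / d: cross product / %, target / %): 1.04: 42.0, 11.2; 2.00: 55.2, 15.1; 5.00: 68.5, 17.2; 12.0: 76.5, 11.7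
- alder (time / d: cross product / %, target / %): 0.833: 63.0, 9.9; 2.00: 76.0, 6.7; 4.00: 81.7, 3.7; 6.00: 80.1, 1.6
- cedar (time / d: cross product / %, target / %): 1.04: 41.5, 7.0; 2.00: 56.8, 10.7; 5.00: 70.9, 11.9; 12.0: 79.5, 9.0

(each reading ± 1 percentage point)

- the analysis behind the earlier runs scatters by 1 percentage point, standard deviation

1. which flask leads in amount of cross product, in percent of the starting material charged ("all alike" within 1.5 percentage points) (Thursday's / Tuesday's / Wednesday's / Saturday's / Monday's / Friday's / all alike)
2. how much cross product is there at the end, in percent of the starting material charged: Thursday's
3. how much cross product is there at the end, in percent of the starting material charged: Tuesday's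
4. how much cross product is there at the end, in percent of the starting material charged: Wednesday's
5. how much cross product is there at the end, in percent of the starting material charged: Saturday's
6. how much cross product is there at the end, in percent of the starting material charged: Monday's
7. how much cross product is there at the end, in percent of the starting material charged: Friday's

The starting material goes two ways: with the second substrate to cross product, and with the partner to target, which then fades, as in the alder run from 9.9 % to 1.6 %. Compare the maple and cedar runs at their first reading. With partner down from 1.2 equiv to 0.90 equiv, target falls from 11.2 % to 7.0 %, while cross product stays at 42.0 % and 41.5 %. So the concentration to watch in the target route is that of the partner. If each route is also first order in starting material, starting material cancels from the ratio of the two rates, and what stays is r = s × [second substrate]/[partner], where s, the selectivity factor, is the rate constant of the cross route over that of the target route. The share of starting material reaching cross product is then r/(1 + r), taken here with the charged amounts.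

At −15 °C, where target is still climbing after the first reading (the maple run goes on from 11.2 % to 15.1 %), cross product over target, times partner over second substrate, reads 4.50 from the maple run and 5.34 from the cedar run, so I take s = 4.92 as a reading with their scatter. In the alder run at 0 °C, target is down to 3.7 % at 4.00 d, so I count what is not cross product as lost by the target route, and the reading of 81.7 % gives s = 2.68, smaller than the cold value.

For Wednesday's, r = 2.23 and the share is 69.1 %. Thursday's and Tuesday's feed the starting material and Saturday's adds it in portions, and since its concentration cancels from r, I give these flasks the same figure. Friday's spends 6.0 d at −20 °C before warming to 0 °C, and with the cold s, read at −15 °C and taken over unchanged, I reckon r = 4.10 and a share of 80.4 %, so I put Friday's first. In Monday's the ratio climbs during the feed of second substrate, and one r does not cover that.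

The forecast also puts Friday's first, at 75 %, below my 80.4 %, with Wednesday's at 71 %, above my 69.1 %, and Monday's at 61 %, holding that “selectivity depends only on partner/substrate”.

The flasks give, at 10 d, 72.8 % for Thursday's, 70.6 % for Tuesday's, 73.0 % for Wednesday's, 70.4 % for Saturday's, 70.4 % for Monday's and 78.8 % for Friday's, so Friday's leads.

    starting material + partner ⇌ target (K = 23.0 /M, k = 1.10 × 10⁻⁴ /M/s, Ea = 77.0 kJ/mol, ΔH = −50.0 kJ/mol)
    second substrate + partner → second product (k = 3.10 × 10⁻⁶ /M/s, Ea = 75.0 kJ/mol)
    starting material + second substrate → cross product (k = 3.30 × 10⁻⁴ /M/s, Ea = 51.0 kJ/mol)
    target → over-reaction product (k = 7.10 × 10⁻⁶ /s, Ea = 85.0 kJ/mol)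
    (constants at 0 °C)

Take the neighbour of Friday's that is charged with 1.70 equiv of second substrate, the other charges and the time as in Friday's. The same cold s now gives r = 6.97, larger than the 4.10 of Friday's, and a share of 87.4 %. Friday's itself, reckoned at 80.4 %, stands at 78.8 %. The neighbour ends with 91.4 % cross product and 8.23 % over-reaction product.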